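**Assumption:** (+)-sclareolide (3aR,5aS,9aS,9bR) is bought as the chiral starting material. The target's decalin is the normal-series skeleton (5S,8S,9R,10S) after a 4,9-friedo rearrangement, and I checked that the shifts below reproduce the given SMILES.

## Retrosynthetic overview
1. Ilimaquinone ⇒ 5-O-methylation (regioselective) of the 2,5-dihydroxy-3-alkylbenzoquinone 6, the embelin→5-O-methylembelin pattern.
2. 6 ⇒ photochemical decarboxylative radical addition of the neopentyl-type radical C9–CH2•, from the N-hydroxyphthalimide (NHPI) ester 4, to commercial 2,5-dihydroxybenzoquinone 5. This forms the ArCH2–C bond.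
3. 4 ⇐ acid 2 ⇐ (+)-sclareolide 1. One cationic cascade does the following:
   - lactone C8–O ionization;
   - four suprafacial 1,2-shifts (H-9→C8, Me-10→C9, H-5→C10, Me-4→C5);
   - kinetic deprotonation to the exocyclic methylene.
4. Both decalin rings and all four stereocentres come pre-formed or are controlled by sclareolide. The only ring built is none; the quinone ring is purchased.

## Route

**Step 1**
Reactants: 1, (+)-sclareolide
Product: 2, [(1R,2S,4aS,8aS)-1,2,4a-trimethyl-5-methylidene-decahydronaphthalen-1-yl]acetic acid (4,9-friedodrimane acid)
Conditions: BF3·OEt2 (4 equiv), 2,6-di-tert-butyl-4-methylpyridine (1.5 equiv), CH2Cl2, 0 → 25 °C, 6 h; then aq. HCl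
Reagents that add atoms: none
Why: Proposed new method: BF3 ionizes the tertiary C8–O bond of the lactone to a C8 cation that is held as a BF3-carboxylate. Four anti-periplanar, face-retentive Wagner–Meerwein shifts follow (H-9α→C8, Me-10β→C9, H-5α→C10, Me-4β→C5), and the hindered pyridine then removes a proton from the accessible C4 methyl rather than from ring C3. The closest known reaction is the biomimetic BF3-induced drimane→4,9-friedodrimane (avarane) cascade of 8-ols and 8-enes. Because every shift is suprafacial, the new centres come out as 5β-Me, 10α-H (trans ring fusion), 9β-Me/9α-CH2CO2H and 8β-Me/8α-H, with no external chiral agent.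

**Step 2**
Reactants: 2; 3, N-hydroxyphthalimide
Product: 4, NHPI ester of 2 (1,3-dioxoisoindolin-2-yl ester)
Conditions: NHPI (1.2 equiv), DIC (1.2 equiv), DMAP (0.1 equiv), CH2Cl2, 25 °C, 4 h
Reagents that add atoms: N-hydroxyphthalimide, O=C1c2ccccc2C(=O)N1O. DIC and DMAP add no atoms.
Why: Steglich-type carbodiimide esterification gives the redox-active ester; no stereocentre is touched and the alkene is inert.

**Step 3**
Reactants: 4; 5, 2,5-dihydroxy-1,4-benzoquinone
Product: 6, 2,5-dihydroxy-3-{[(1R,2S,4aS,8aS)-1,2,4a-trimethyl-5-methylidene-decahydronaphthalen-1-yl]methyl}-1,4-benzoquinone (stereodescriptors as drawn in the SMILES in the list)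
Conditions: fac-Ir(ppy)3 (2 mol %), 5 (3 equiv), DMSO, blue LEDs (456 nm), 25 °C, 18 h; then open to air, 1 M HCl workup
Reagents that add atoms: none beyond the named reactant 5
Why: Photoexcited Ir(III)* reduces the redox-active ester by single-electron transfer, and loss of CO2 and phthalimide anion gives the primary C9–CH2• radical. This nucleophilic radical adds to the free C–H of quinone 5 (Giese/Minisci-type addition to a quinone), and Ir(IV) oxidizes the resulting semiquinone to close the cycle. Air or excess 5 re-oxidizes to the quinone. The radical is not stereogenic, so the ring stereocentres are unaffected, and the alkene survives because the radical is nucleophilic and quinone-selective.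

**Step 4**
Reactants: 6; 7, trimethylsilyldiazomethane
Product: 8, ilimaquinone
Conditions: TMSCHN2 (1.1 equiv), MeOH/toluene (1:4), 0 °C, 30 min
Reagents that add atoms: TMSCHN2, C[Si](C)(C)C=[N+]=[N-] (supplies the OMe methyl)
Why: Diazomethane-type O-methylation of the most acidic vinylogous-acid OH; the C5–OH is more acidic and less hindered than the C2–OH beside the bulky substituent. This is the same selectivity that gives 5-O-methylembelin from embelin.

## Compound list
1 | (+)-sclareolide | C[C@]12CCCC(C)(C)[C@@H]1CC[C@@]3(C)OC(=O)C[C@H]23 | starting material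
2 | 4,9-friedodrimane acetic acid | C=C1CCC[C@H]2[C@](C)(CC(=O)O)[C@@H](C)CC[C@]12C | intermediate
3 | N-hydroxyphthalimide | O=C1c2ccccc2C(=O)N1O | starting material
4 | NHPI ester of 2 | C=C1CCC[C@H]2[C@](C)(CC(=O)ON3C(=O)c4ccccc4C3=O)[C@@H](C)CC[C@]12C | intermediate
5 | 2,5-dihydroxy-1,4-benzoquinone | O=C1C=C(O)C(=O)C=C1O | starting material
6 | 2,5-dihydroxy-3-alkyl-1,4-benzoquinone | C=C1CCC[C@H]2[C@](C)(CC3=C(O)C(=O)C=C(O)C3=O)[C@@H](C)CC[C@]12C | intermediate
7 | trimethylsilyldiazomethane | C[Si](C)(C)C=[N+]=[N-] | starting material
8 | ilimaquinone | C=C1CCC[C@H]2[C@](C)(CC3=C(O)C(=O)C=C(OC)C3=O)[C@@H](C)CC[C@]12C | target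

## Totals
Total steps: 4. Longest linear sequence: 4.

## Three steps most likely to fail
1. **Step 1 (the proposed new method): cascade and exocyclic selectivity.** The cascade may stall at an intermediate cation or lactone, or give the Δ3 alkene. Fallback (known chemistry, different approach): reduce 1 with LiAlH4 to the 8α,12-diol and protect the primary OH. Rearrange the tertiary 8-ol with BF3·OEt2, as in the precedented drimane-8-ol cascades. Separate the Δ4(11) and Δ3 isomers on AgNO3–silica, then deprotect and oxidize the primary alcohol to the acid 2 (TEMPO/BAIB, then NaClO2).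
2. **Step 3: photochemical coupling.** Yield and mono- versus di-alkylation of the poorly soluble hydroxyquinone are the concerns. Fallback: skip step 2 and run the classical Ag(I)/persulfate (Fieser–Kochi-type) decarboxylative alkylation of 5 directly with acid 2 in MeCN/H2O at 70 °C.
3. **Step 4: regioselective mono-O-methylation.** A mixture of the 2-OMe, 5-OMe and dimethyl ethers is possible. Fallback: make 2-hydroxy-5-methoxy-1,4-benzoquinone by mono-hydrolysis of commercial 2,5-dimethoxybenzoquinone and use it in place of 5 in step 3, which removes step 4. Separate the regioisomers chromatographically.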